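All constants are made up; the rest is arithmetic.

We read every flask at 3.0 min, so the question is how many times a catalyst can go round in that time, and whether Q lasts that long.

| flask | L | Q | X | temperature | time |
|---|---|---|---|---|---|
| north-west | 0.77 M | 0.809 M | 10 mM | 60 °C | 3.0 min |
| north-east | 0.77 M | 0.809 M | 10 mM | 100 °C | 3.0 min |
| east | 0.77 M | 0.809 M | 10 mM | 80 °C | 3.0 min |

    Q + X → Q.X (k1 = 2.7 /M/s, Ea1 = 54.0 kJ/mol)
    L + Q.X ⇌ L.Q.X (K2 = 88 /M, k2 = 2.8 /M/s, Ea2 = 65.0 kJ/mol, ΔH2 = 1.00 kJ/mol)
    L.Q.X → Z (k3 = 12 /s, Ea3 = 80.0 kJ/mol)
    Z → X + E (k4 = 0.57 /s, Ea4 = 97.0 kJ/mol)
    Q → J (k5 = 0.031 /s, Ea5 = 98.0 kJ/mol)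
    (constants at 100 °C)

- the list of constants is for 100 °C, to be carried to other temperatures by the activation energies and enthalpies

- which flask leads in amount of E, in percent of the L charged ("all alike" within 1.5 percentage points) (north-west / north-east / east / all alike)
- how much E is there at the end, in percent of the L charged: north-west
- how much E is there at the end, in percent of the L charged: north-east
- how much E is there at the end, in percent of the L charged: east

The catalyst passes through its forms in series: X takes up Q, Q.X binds L, L.Q.X becomes Z, and Z releases E and X. Meanwhile Q decays to J on its own. Take north-west, at 60 °C. The stage from Z takes 74.9 s there, and we add the other stage time constants at the charged concentrations. This gives 86.2 s for τ, the turnover time: the mean time for one catalyst to go once round the cycle.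

In the first instants of north-west, the catalyst fills the forms up to Z, a lag of 11.3 s. In the middle of north-west, Z is the resting state and the step from it the rate-limiting step, since that stage takes 86.9% of τ. Q in north-west meanwhile has a decay time constant of 23.9 min, longer than the reading time, so we keep τ to the end. North-west therefore counts (time minus lag)/τ = 1.96 turnovers, which makes 2.54% of L into E.

East, at 80 °C, has τ = 13.4 s, so its count gives 17.4%. That figure is on the high side, because the decay time constant of Q is about as long as the reading time, and τ grows as Q falls.

In north-east, at 100 °C, τ is 2.76 s, and the count at that τ gives 84.7%. But Q there has a decay time constant of 32.3 s, far shorter than the reading time, so control passes from the clock to Q. Write τ = a + b/Q, with a = 2.30 s and b the inverse of the first rate constant. With C the catalyst charge, d the decay constant and Qc the Q charged, dividing the cycle's take of Q by the total loss of Q removes time. Integrating gives E = (C/(d·a))·ln(1 + d·a·Qc/(C + d·b)) = 0.183 M, or 23.8% of L. This estimate stands above the east count, so we expect north-east to lead.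

The forecast gives 2.5% for north-west, 23.6% for north-east and 15.8% for east, with north-east in the lead, and says of north-east: “Q dies with a lifetime of about 32 s”.

The simulation gives 2.54% for north-west, 23.9% for north-east and 15.8% for east, and north-east leads.

Our count for north-west stands at 2.54% against 2.54%. The neighbour is north-west with 0.040 M of X. Our τ contains no catalyst term, so our count for the neighbour stays at 1.96 turnovers, which gives 10.2% of L as E. The simulated neighbour gives 10.1%, with 75% of its Q still there.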